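**Plan**

- Numbering: drimane C1–C12 (C8=C12 is the exocyclic methylene, C7 its CH2 neighbour in ring B, C9 carries C11H2, C10 the angular methyl, C4 the gem-dimethyl); epoxyquinone carbons 1'–6' (C1' carries C11).
- Cuts, in retrosynthetic order: HMG ester C–O; epoxide and C3' ketone (back to a para-methoxyphenol); ring B at C7–C8; C9–C11; C10–C9 and C5–C6 on a ring-A enone.
- Feature used: C8 is an sp2 carbon bonded only to C12H2, C9 and the unsubstituted methylene C7, so C7–C8 is an alkenyl–primary-alkyl bond; an enol triflate at C8 (from a methyl ketone on C9) and a borane at C7 (from a vinyl group on C5) close ring B with the exocyclic alkene already in place.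
- Forward: ring A is bought; C5–C6 and C10–C9 come from one conjugate addition/enolate alkylation; C9–C11 from benzylation with the aryl fragment; ring B from hydroboration/B-alkyl Suzuki coupling; then arene → quinone monoketal → epoxide → epoxyquinone, with the HMG ester attached before the oxidation.
- Stereochemistry: C5 from a chiral copper catalyst, C10 by alkylation anti to the new vinyl group, C9 by substrate control (A(1,3) strain), C1'/C2' by tartrate-mediated nucleophilic epoxidation, the HMG carbinol from (R)-mevalonolactone.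

Key step: step 11

Assumption: the sense of induction of the chiral ligand in step 5 and of the tartrate in step 18 is taken by analogy with simpler substrates; in each case the enantiomer that gives the drawn product is meant.

**Route**

Step 1
Reactants: 1 4-bromo-2,5-dimethoxybenzaldehyde
Product: 2 4-bromo-2-hydroxy-5-methoxybenzaldehyde
Conditions: BCl3 (1.2 equiv), CH2Cl2, −78 → 0 °C; aq. work-up
Reagents that add atoms: none
Why: Chelation of BCl3 between the aldehyde oxygen and the ortho methoxy group should direct ether cleavage to that methyl group only (regioselective aryl methyl ether cleavage), which differentiates the two ring oxygens for the later quinone monoketal.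

Step 2
Reactants: 2 4-bromo-2-hydroxy-5-methoxybenzaldehyde
Product: 3 4-bromo-5-methoxy-2-[(triisopropylsilyl)oxy]benzaldehyde
Conditions: iPr3SiCl, imidazole, DMF, rt
Reagents that add atoms: chlorotriisopropylsilane, CC(C)[Si](Cl)(C(C)C)C(C)C
Why: Silylation of the phenol gives an aryl silyl ether that should survive the amide bases, MeLi and the palladium steps ahead and is removed by fluoride.

Step 3
Reactants: 3 4-bromo-5-methoxy-2-[(triisopropylsilyl)oxy]benzaldehyde
Product: 4 {4-bromo-5-methoxy-2-[(triisopropylsilyl)oxy]phenyl}methanol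
Conditions: NaBH4, MeOH/THF, 0 °C
Reagents that add atoms: none
Why: Borohydride reduction of the aldehyde to the benzylic alcohol.

Step 4
Reactants: 4 {4-bromo-5-methoxy-2-[(triisopropylsilyl)oxy]phenyl}methanol
Product: 5 [5-bromo-2-(bromomethyl)-4-methoxyphenoxy]triisopropylsilane
Conditions: CBr4, PPh3, CH2Cl2, 0 °C
Reagents that add atoms: tetrabromomethane, BrC(Br)(Br)Br
Why: The Appel reaction should convert the benzylic alcohol into the bromide under neutral conditions that spare the aryl silyl ether.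

Step 5
Reactants: 6 2,4,4-trimethylcyclohex-2-en-1-one; 7 vinylmagnesium bromide; 8 tert-butyl bromoacetate
Product: 10 tert-butyl 2-[(1R,2S)-2-ethenyl-1,3,3-trimethyl-6-oxocyclohexyl]acetate, via bromomagnesium enolate 9 (not isolated)
Conditions: Cu(OTf)2 (4 mol%), chiral hydroxyalkyl imidazolinium hexafluorophosphate (NHC precursor, 5 mol%), Et2O, −30 °C, slow addition of 7; then 8, DMPU, −30 → 0 °C
Reagents that add atoms: none
Why: Copper-catalysed asymmetric conjugate addition of a Grignard reagent to an α-methyl cycloalkenone with trapping of the magnesium enolate; the chiral NHC–copper complex should set C5, and the bromoacetate should enter the enolate anti to the new vinyl group, which sets C10 with the C9 arm trans to the C6=C7 arm.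

Step 6
Reactants: 10 tert-butyl 2-[(1R,2S)-2-ethenyl-1,3,3-trimethyl-6-oxocyclohexyl]acetate
Product: 12 tert-butyl 2-[(1R,2S)-2-ethenyl-1,3,3-trimethylcyclohexyl]acetate, via tosylhydrazone 11 (not isolated)
Conditions: TsNHNH2, EtOH, 70 °C; evaporation; catecholborane, CHCl3, 0 °C → rt; NaOAc·3H2O, reflux
Reagents that add atoms: none
Why: Caglioti-type reduction of the tosylhydrazone (hydride addition, loss of sulfinate and N2) should turn the C1 carbonyl, which has served its purpose as activating group, into CH2 without touching the vinyl group, the ester or the two stereocentres.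

Step 7
Reactants: 12 tert-butyl 2-[(1R,2S)-2-ethenyl-1,3,3-trimethylcyclohexyl]acetate; 5 [5-bromo-2-(bromomethyl)-4-methoxyphenoxy]triisopropylsilane
Product: 13 tert-butyl (2R)-3-{4-bromo-5-methoxy-2-[(triisopropylsilyl)oxy]phenyl}-2-[(1S,2S)-2-ethenyl-1,3,3-trimethylcyclohexyl]propanoate
Conditions: LiN(iPr)2, THF, −78 → −20 °C; then 5, DMPU, −78 → −30 °C
Reagents that add atoms: none
Why: Ester enolate alkylation forms C9–C11; A(1,3) strain with the enolate oxygen substituent should hold the C10 methyl in the enolate plane, the C5 methine (vinyl group, gem-dimethyl neighbour) should shield one face, and the benzyl bromide should enter from the C1 side to give the C9 configuration of the target.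

Step 8
Reactants: 13 tert-butyl (2R)-3-{4-bromo-5-methoxy-2-[(triisopropylsilyl)oxy]phenyl}-2-[(1S,2S)-2-ethenyl-1,3,3-trimethylcyclohexyl]propanoate
Product: 14 (2R)-3-{4-bromo-5-methoxy-2-[(triisopropylsilyl)oxy]phenyl}-2-[(1S,2S)-2-ethenyl-1,3,3-trimethylcyclohexyl]propanoic acid
Conditions: CF3CO2H/CH2Cl2 (1:4), 0 °C → rt
Reagents that add atoms: none
Why: Acidolysis of the tert-butyl ester should proceed without enolisation at C9 and should leave the monosubstituted alkene and the aryl silyl ether intact.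

Step 9
Reactants: 14 (2R)-3-{4-bromo-5-methoxy-2-[(triisopropylsilyl)oxy]phenyl}-2-[(1S,2S)-2-ethenyl-1,3,3-trimethylcyclohexyl]propanoic acid
Product: 15 (3R)-4-{4-bromo-5-methoxy-2-[(triisopropylsilyl)oxy]phenyl}-3-[(1S,2S)-2-ethenyl-1,3,3-trimethylcyclohexyl]butan-2-one
Conditions: MeLi (4 equiv), Et2O/THF, 0 °C → rt; inverse quench into cold aq. NH4Cl
Reagents that add atoms: methyllithium, C[Li]
Why: Addition of methyllithium to the lithium carboxylate should give a dilithio ketone hydrate that collapses to the methyl ketone only on work-up (ketone synthesis from a carboxylic acid), so C8 gains C12 without over-addition and the hindered C9–H is not removed.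

Step 10
Reactants: 15 (3R)-4-{4-bromo-5-methoxy-2-[(triisopropylsilyl)oxy]phenyl}-3-[(1S,2S)-2-ethenyl-1,3,3-trimethylcyclohexyl]butan-2-one
Product: 16 (3R)-4-{4-bromo-5-methoxy-2-[(triisopropylsilyl)oxy]phenyl}-3-[(1S,2S)-2-ethenyl-1,3,3-trimethylcyclohexyl]but-1-en-2-yl trifluoromethanesulfonate
Conditions: KN(SiMe3)2, THF, −78 °C; then PhNTf2, −78 → −20 °C
Reagents that add atoms: N-phenylbis(trifluoromethanesulfonimide), O=S(=O)(N(c1ccccc1)S(=O)(=O)C(F)(F)F)C(F)(F)F
Why: Kinetic deprotonation should occur at the methyl group C12 and not at the hindered methine C9, and O-sulfonylation of that enolate gives the 1,1-disubstituted enol triflate with C9 untouched.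

Step 11
Reactants: 16 (3R)-4-{4-bromo-5-methoxy-2-[(triisopropylsilyl)oxy]phenyl}-3-[(1S,2S)-2-ethenyl-1,3,3-trimethylcyclohexyl]but-1-en-2-yl trifluoromethanesulfonate
Product: 18 [5-bromo-4-methoxy-2-{[(1S,4aS,8aS)-5,5,8a-trimethyl-2-methylidenedecahydronaphthalen-1-yl]methyl}phenoxy]triisopropylsilane, via B-alkyl-9-BBN adduct 17 (not isolated)
Conditions: 9-BBN (1.5 equiv), THF, rt → 40 °C; then Pd(dppf)Cl2 (10 mol%), AsPh3 (10 mol%), aq. K3PO4 (3 M), THF/DMF, rt → 45 °C, degassed
Reagents that add atoms: none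
Why: 9-BBN should add anti-Markovnikov to the vinyl group and put boron on C7; zerovalent palladium then inserts into the C8–OTf bond, the base-activated borate hands C7 to the divalent alkenylpalladium, and reductive elimination joins C7 to C8. The closest known reaction type is the intramolecular B-alkyl Suzuki–Miyaura coupling of an ω-alkenyl alkenyl triflate or halide to a methylenecycloalkane. Ring B closes as a six-membered ring by reductive elimination from a seven-membered palladacycle (formally 6-exo, C8=C12 stays exocyclic), and the trans-diequatorial C5 and C10 arms on chair ring A lead to the trans-decalin. No stereocentre is formed, and C5, C9 and C10 are carried through because no enolisable position remains next to C9 once C8 is the enol triflate. The step needs hydroboration of the monosubstituted vinyl group in preference to the electron-poor 1,1-disubstituted enol triflate, which the selectivity of 9-BBN should secure. It also needs oxidative addition at the alkenyl triflate in preference to the electron-rich, ortho-substituted aryl bromide, which Pd(dppf)Cl2/AsPh3 at or below 45 °C should secure.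

Step 12
Reactants: 18 [5-bromo-4-methoxy-2-{[(1S,4aS,8aS)-5,5,8a-trimethyl-2-methylidenedecahydronaphthalen-1-yl]methyl}phenoxy]triisopropylsilane
Product: 19 (2-methoxy-4-{[(1S,4aS,8aS)-5,5,8a-trimethyl-2-methylidenedecahydronaphthalen-1-yl]methyl}-5-[(triisopropylsilyl)oxy]phenyl)methanol
Conditions: Bu3SnCH2OH, Pd(PPh3)4 (10 mol%), 1,4-dioxane, 95 °C
Reagents that add atoms: (tributylstannyl)methanol, CCCC[Sn](CCCC)(CCCC)CO
Why: Stille coupling of the aryl bromide with the hydroxymethylstannane should install the C4' hydroxymethyl group in one step under neutral conditions that spare the exocyclic alkene and the silyl ether.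

Step 13
Reactants: 20 (R)-mevalonolactone
Product: 22 4-methoxybenzyl (3R)-3,5-dihydroxy-3-methylpentanoate, via sodium mevalonate 21 (not isolated)
Conditions: NaOH (1.0 equiv), H2O, rt; lyophilisation; 4-MeOC6H4CH2Cl, Bu4NI (cat.), DMF, rt
Reagents that add atoms: sodium hydroxide, [Na+].[OH-]; 4-methoxybenzyl chloride, COc1ccc(CCl)cc1
Why: Saponification of the lactone and O-alkylation of the carboxylate should protect the original carboxyl arm as its PMB ester; the tertiary carbinol comes unchanged from the chiral pool.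

Step 14
Reactants: 22 4-methoxybenzyl (3R)-3,5-dihydroxy-3-methylpentanoate
Product: 23 (3R)-3-hydroxy-5-[(4-methoxybenzyl)oxy]-3-methyl-5-oxopentanoic acid
Conditions: TEMPO (20 mol%), PhI(OAc)2 (2.2 equiv), MeCN/H2O (1:1), 0 °C → rt
Reagents that add atoms: water, O
Why: Oxoammonium oxidation of the primary alcohol through the aldehyde hydrate should give the acid; the oxidised arm later becomes the ester arm of the target, which is why the (R)-lactone is the source of the (S)-HMG ester.

Step 15
Reactants: 19 (2-methoxy-4-{[(1S,4aS,8aS)-5,5,8a-trimethyl-2-methylidenedecahydronaphthalen-1-yl]methyl}-5-[(triisopropylsilyl)oxy]phenyl)methanol; 23 (3R)-3-hydroxy-5-[(4-methoxybenzyl)oxy]-3-methyl-5-oxopentanoic acid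
Product: 24 mixed HMG diester (4-methoxybenzyl ester at one carboxyl, benzylic ester of 19 at the other, free tertiary OH, carbinol configuration of the target)
Conditions: EDC·HCl, DMAP (cat.), CH2Cl2, 0 °C → rt
Reagents that add atoms: none
Why: Steglich esterification of the only free (primary, benzylic) hydroxyl; the tertiary β-hydroxyl of the acid should not compete.

Step 16
Reactants: 24 mixed HMG diester
Product: 25 phenol (24 without the triisopropylsilyl group)
Conditions: Bu4NF, AcOH (1:1), THF, 0 °C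
Reagents that add atoms: none
Why: Buffered fluoride should cleave the aryl silyl ether selectively; the acyloxymethyl group is meta to the phenol, so no quinone methide can form.

Step 17
Reactants: 25 phenol
Product: 26 quinone monoketal (4,4-dimethoxycyclohexa-2,5-dien-1-one; C6' carbonyl, C3' dimethyl ketal, C1' drimanylmethyl, C4' acyloxymethyl)
Conditions: PhI(OAc)2, MeOH, 0 °C
Reagents that add atoms: methanol, CO
Why: Oxidative dearomatisation of a para-methoxyphenol with PhI(OAc)2 in methanol; methanol adds at the methoxy-bearing carbon, so the free carbonyl ends up at C6', next to C1'.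

Step 18
Reactants: 26 quinone monoketal
Product: 27 (1'R,2'S)-epoxy monoketal (epoxide across C1'–C2')
Conditions: Ph3COOH, NaN(SiMe3)2, L-(+)-diisopropyl tartrate, toluene, −60 → −40 °C
Reagents that add atoms: trityl hydroperoxide, OOC(c1ccccc1)(c1ccccc1)c1ccccc1
Why: Weitz–Scheffer-type nucleophilic epoxidation; the peroxide should add at C2', the only unsubstituted β-carbon of the dienone (C4' is substituted and flanked by the ketal), and the sodium tartrate–peroxide aggregate is meant to set the face at C1'/C2'.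

Step 19
Reactants: 27 (1'R,2'S)-epoxy monoketal
Product: 29 4'-oxomacrophorin D, via epoxy ketal acid 28 (not isolated)
Conditions: CF3CO2H (10% v/v), anisole, CH2Cl2, 0 °C; then H2O, 0 °C → rt
Reagents that add atoms: water, O
Why: Acidolysis of the PMB ester (cation trapped by anisole) followed by hydrolysis of the dimethyl ketal should unveil the acid and the C3' ketone; the epoxyquinone and the ester are acid-stable, and the short, cold exposure is chosen to spare the exocyclic alkene.

**Compound list**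

1 | 4-bromo-2,5-dimethoxybenzaldehyde | COc1cc(C=O)c(OC)cc1Br | starting material
2 | 4-bromo-2-hydroxy-5-methoxybenzaldehyde | COc1cc(C=O)c(O)cc1Br | intermediate
3 | 4-bromo-5-methoxy-2-[(triisopropylsilyl)oxy]benzaldehyde | COc1cc(C=O)c(O[Si](C(C)C)(C(C)C)C(C)C)cc1Br | intermediate
4 | {4-bromo-5-methoxy-2-[(triisopropylsilyl)oxy]phenyl}methanol | COc1cc(CO)c(O[Si](C(C)C)(C(C)C)C(C)C)cc1Br | intermediate
5 | [5-bromo-2-(bromomethyl)-4-methoxyphenoxy]triisopropylsilane | COc1cc(CBr)c(O[Si](C(C)C)(C(C)C)C(C)C)cc1Br | intermediate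
6 | 2,4,4-trimethylcyclohex-2-en-1-one | CC1=CC(C)(C)CCC1=O | starting material
7 | vinylmagnesium bromide | C=C[Mg]Br | starting material
8 | tert-butyl bromoacetate | CC(C)(C)OC(=O)CBr | starting material
9 | bromomagnesium (3S)-3-ethenyl-2,4,4-trimethylcyclohex-1-en-1-olate | C=C[C@H]1C(C)(C)CCC(O[Mg]Br)=C1C | intermediate
10 | tert-butyl 2-[(1R,2S)-2-ethenyl-1,3,3-trimethyl-6-oxocyclohexyl]acetate | C=C[C@H]1C(C)(C)CCC(=O)[C@]1(C)CC(=O)OC(C)(C)C | intermediate
11 | tosylhydrazone of 10 | C=C[C@H]1C(C)(C)CCC(=NNS(=O)(=O)c2ccc(C)cc2)[C@]1(C)CC(=O)OC(C)(C)C | intermediate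
12 | tert-butyl 2-[(1R,2S)-2-ethenyl-1,3,3-trimethylcyclohexyl]acetate | C=C[C@H]1C(C)(C)CCC[C@]1(C)CC(=O)OC(C)(C)C | intermediate
13 | tert-butyl (2R)-3-{4-bromo-5-methoxy-2-[(triisopropylsilyl)oxy]phenyl}-2-[(1S,2S)-2-ethenyl-1,3,3-trimethylcyclohexyl]propanoate | C=C[C@H]1C(C)(C)CCC[C@]1(C)[C@H](C(=O)OC(C)(C)C)Cc1cc(OC)c(Br)cc1O[Si](C(C)C)(C(C)C)C(C)C | intermediate
14 | (2R)-3-{4-bromo-5-methoxy-2-[(triisopropylsilyl)oxy]phenyl}-2-[(1S,2S)-2-ethenyl-1,3,3-trimethylcyclohexyl]propanoic acid | C=C[C@H]1C(C)(C)CCC[C@]1(C)[C@H](C(=O)O)Cc1cc(OC)c(Br)cc1O[Si](C(C)C)(C(C)C)C(C)C | intermediate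
15 | (3R)-4-{4-bromo-5-methoxy-2-[(triisopropylsilyl)oxy]phenyl}-3-[(1S,2S)-2-ethenyl-1,3,3-trimethylcyclohexyl]butan-2-one | C=C[C@H]1C(C)(C)CCC[C@]1(C)[C@H](C(C)=O)Cc1cc(OC)c(Br)cc1O[Si](C(C)C)(C(C)C)C(C)C | intermediate
16 | (3R)-4-{4-bromo-5-methoxy-2-[(triisopropylsilyl)oxy]phenyl}-3-[(1S,2S)-2-ethenyl-1,3,3-trimethylcyclohexyl]but-1-en-2-yl trifluoromethanesulfonate | C=C[C@H]1C(C)(C)CCC[C@]1(C)[C@H](C(=C)OS(=O)(=O)C(F)(F)F)Cc1cc(OC)c(Br)cc1O[Si](C(C)C)(C(C)C)C(C)C | intermediate
17 | B-alkyl-9-BBN adduct of 16 (boron on C7) | C1CCC2CCCC1B2CC[C@H]1C(C)(C)CCC[C@]1(C)[C@H](C(=C)OS(=O)(=O)C(F)(F)F)Cc1cc(OC)c(Br)cc1O[Si](C(C)C)(C(C)C)C(C)C | intermediate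
18 | [5-bromo-4-methoxy-2-{[(1S,4aS,8aS)-5,5,8a-trimethyl-2-methylidenedecahydronaphthalen-1-yl]methyl}phenoxy]triisopropylsilane | C=C1CC[C@H]2C(C)(C)CCC[C@]2(C)[C@H]1Cc1cc(OC)c(Br)cc1O[Si](C(C)C)(C(C)C)C(C)C | intermediate
19 | (2-methoxy-4-{[(1S,4aS,8aS)-5,5,8a-trimethyl-2-methylidenedecahydronaphthalen-1-yl]methyl}-5-[(triisopropylsilyl)oxy]phenyl)methanol | C=C1CC[C@H]2C(C)(C)CCC[C@]2(C)[C@H]1Cc1cc(OC)c(CO)cc1O[Si](C(C)C)(C(C)C)C(C)C | intermediate
20 | (R)-mevalonolactone, (4R)-4-hydroxy-4-methyloxan-2-one | C[C@]1(O)CC(=O)OCC1 | starting material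
21 | sodium (3R)-3,5-dihydroxy-3-methylpentanoate | C[C@](CCO)(O)CC(=O)[O-].[Na+] | intermediate
22 | 4-methoxybenzyl (3R)-3,5-dihydroxy-3-methylpentanoate | C[C@](CCO)(O)CC(=O)OCc1ccc(OC)cc1 | intermediate
23 | (3R)-3-hydroxy-5-[(4-methoxybenzyl)oxy]-3-methyl-5-oxopentanoic acid | C[C@](CC(=O)O)(O)CC(=O)OCc1ccc(OC)cc1 | intermediate
24 | mixed HMG diester of 19 (PMB ester, aryl silyl ether) | C=C1CC[C@H]2C(C)(C)CCC[C@]2(C)[C@H]1Cc1cc(OC)c(COC(=O)C[C@@](C)(O)CC(=O)OCc3ccc(OC)cc3)cc1O[Si](C(C)C)(C(C)C)C(C)C | intermediate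
25 | phenol from 24 | C=C1CC[C@H]2C(C)(C)CCC[C@]2(C)[C@H]1Cc1cc(OC)c(COC(=O)C[C@@](C)(O)CC(=O)OCc3ccc(OC)cc3)cc1O | intermediate
26 | quinone monoketal (C6' carbonyl, C3' dimethyl ketal) | C=C1CC[C@H]2C(C)(C)CCC[C@]2(C)[C@H]1CC1=CC(OC)(OC)C(COC(=O)C[C@@](C)(O)CC(=O)OCc2ccc(OC)cc2)=CC1=O | intermediate
27 | (1'R,2'S)-epoxy monoketal, PMB ester | C=C1CC[C@H]2C(C)(C)CCC[C@]2(C)[C@H]1C[C@@]12O[C@@H]1C(OC)(OC)C(COC(=O)C[C@@](C)(O)CC(=O)OCc1ccc(OC)cc1)=CC2=O | intermediate
28 | (1'R,2'S)-epoxy monoketal, free acid | C=C1CC[C@H]2C(C)(C)CCC[C@]2(C)[C@H]1C[C@@]12O[C@@H]1C(OC)(OC)C(COC(=O)C[C@@](C)(O)CC(=O)O)=CC2=O | intermediate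
29 | 4'-oxomacrophorin D | C=C1CC[C@H]2C(C)(C)CCC[C@]2(C)[C@H]1C[C@@]12O[C@@H]1C(=O)C(COC(=O)C[C@@](C)(O)CC(=O)O)=CC2=O | target

**Totals and risks**

Total step count: 19. Longest linear sequence: 15 steps (from 1 through steps 1–4, 7–12 and 15–19; 13 steps from enone 6).

Three steps most likely to fail:

1. Step 5. The copper-catalysed vinyl transfer to a hindered α-methyl enone may proceed with low enantioselectivity or with competing 1,2-addition, and proton transfer may compete with C-alkylation of the hindered magnesium enolate. The fallback sets out from 6 and comes back at 10. A 1,4-addition of potassium vinyltrifluoroborate to 6 catalysed by [Rh(cod)2]BF4 and the matching BINAP enantiomer (toluene/H2O, 100 °C) should give (3R)-3-ethenyl-2,4,4-trimethylcyclohexan-1-one F1 as a mixture at C2. Equilibrating silylation (Me3SiCl, NaI, Et3N, MeCN) should give the tetrasubstituted enol ether {[(3S)-3-ethenyl-2,4,4-trimethylcyclohex-1-en-1-yl]oxy}trimethylsilane F2. MeLi in THF then releases the lithium enolate regiospecifically, and 8 alkylates it anti to the vinyl group to give 10.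

2. Step 7. Facial selectivity may be poor in the alkylation next to the quaternary carbon, since the substrate bias rests on a conformational model. The fallback sets out from 12 and comes back at 14. CF3CO2H should cleave 12 to 2-[(1R,2S)-2-ethenyl-1,3,3-trimethylcyclohexyl]acetic acid F3. Pivaloyl chloride/Et3N and then the lithium salt of (4R)-4-benzyl-1,3-oxazolidin-2-one should give the imide (4R)-4-benzyl-3-{2-[(1R,2S)-2-ethenyl-1,3,3-trimethylcyclohexyl]acetyl}-1,3-oxazolidin-2-one F4. NaN(SiMe3)2 and 5 should then give the benzylated imide F5 under auxiliary control (chelated Z-enolate, attack anti to the auxiliary benzyl group, the same sense as the substrate bias). LiOH/H2O2 releases 14.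

3. Step 18. Facial selectivity may be poor because the stereocentres of the decalin are remote and the substrate offers no anchoring hydroxyl to the tartrate aggregate. The fallback sets out from 26 and comes back at 29. Ketal exchange with (2R,4R)-pentane-2,4-diol (pyridinium p-toluenesulfonate, benzene, removal of MeOH) should give the C2-symmetric spiro-dioxane ketal F6. Epoxidation with t-BuOOH/DBU in CH2Cl2, now under control of the chiral ketal, should give the epoxy ketal F7 (the diol enantiomer is chosen to match). Aqueous CF3CO2H with anisole then removes the ketal and the PMB ester to give 29.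

**Further compounds**

F1 | step 5 | (3R)-3-ethenyl-2,4,4-trimethylcyclohexan-1-one (C2 epimers) | C=C[C@H]1C(C)(C)CCC(=O)C1C
F2 | step 5 | {[(3S)-3-ethenyl-2,4,4-trimethylcyclohex-1-en-1-yl]oxy}trimethylsilane | C=C[C@H]1C(C)(C)CCC(O[Si](C)(C)C)=C1C
F3 | step 7 | 2-[(1R,2S)-2-ethenyl-1,3,3-trimethylcyclohexyl]acetic acid | C=C[C@H]1C(C)(C)CCC[C@]1(C)CC(=O)O
F4 | step 7 | (4R)-4-benzyl-3-{2-[(1R,2S)-2-ethenyl-1,3,3-trimethylcyclohexyl]acetyl}-1,3-oxazolidin-2-one | C=C[C@H]1C(C)(C)CCC[C@]1(C)CC(=O)N1C(=O)OC[C@H]1Cc1ccccc1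
F5 | step 7 | (4R)-4-benzyl-3-[(2R)-3-{4-bromo-5-methoxy-2-[(triisopropylsilyl)oxy]phenyl}-2-[(1S,2S)-2-ethenyl-1,3,3-trimethylcyclohexyl]propanoyl]-1,3-oxazolidin-2-one | C=C[C@H]1C(C)(C)CCC[C@]1(C)[C@H](C(=O)N1C(=O)OC[C@H]1Cc1ccccc1)Cc1cc(OC)c(Br)cc1O[Si](C(C)C)(C(C)C)C(C)C
F6 | step 18 | quinone mono-[(4R,6R)-4,6-dimethyl-1,3-dioxane] ketal analogue of 26 | C=C1CC[C@H]2C(C)(C)CCC[C@]2(C)[C@H]1CC1=CC2(O[C@H](C)C[C@@H](C)O2)C(COC(=O)C[C@@](C)(O)CC(=O)OCc2ccc(OC)cc2)=CC1=O
F7 | step 18 | (1'R,2'S)-epoxide of F6 | C=C1CC[C@H]2C(C)(C)CCC[C@]2(C)[C@H]1C[C@@]12O[C@@H]1C1(O[C@H](C)C[C@@H](C)O1)C(COC(=O)C[C@@](C)(O)CC(=O)OCc1ccc(OC)cc1)=CC2=O
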